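**Plan**
Numbering: the lactone is C9'(=O)–C8'–C8–C9H2–O. C7' and C7 are the arylmethyl carbons on C8' and C8. C7''–C9'' is the arylglycerol chain. C2, C3 and ring C belong to the dihydrobenzofuran.
Cuts, in order: C9–C8 (lactone OCH2 to ring carbon C8), C8'–C7' (enolate alkylation), C7=C8 (Wittig), C7''–C8'' and the ArO–CH2 bond (aldol, Williamson), and C2–C3 of the dihydrobenzofuran (carbene C–H insertion).
Enabling feature: C8 bears both the lactone OCH2 (C9) and the C7 methylene bound to ring C, so C7–C8 can be carried as a styrene. The chain C9–O–C9'(=O)–C8'–C8=C7 is then a hex-5-enyl array: an acyloxymethyl radical at C9 closes 5-exo on C8 and leaves a C7 radical stabilised by ring C.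
Forward: fragment A (the 8-O-4' benzylic bromide) and fragment C (the dihydrobenzofuran butenoyl imide) are made separately and joined at C8'–C7'. The lactone ring arises last, already at the right oxidation pattern, and two deprotections follow.
Stereochemistry: C8'' comes from an Evans syn aldol and C7'' from a Mitsunobu inversion. C2 comes from a chiral dirhodium carboxylate and C3 from epimerisation to trans. C8' comes from an Evans alkylation, and C8 from 1,2-induction by C8' in the ring closure.

Key step: step 21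

Assumption: in step 12 the R-configured catalyst is taken to give the 2S centre, by analogy with related 2-(benzyloxy)aryl diazoacetates; if the sense is opposite, the S-configured catalyst is used with no other change.

Step 1
Reactants: 1 (R)-4-benzyloxazolidin-2-one; 2 chloroacetyl chloride
Product: 3 (R)-4-benzyl-3-(chloroacetyl)oxazolidin-2-one
Conditions: n-BuLi, THF, −78 °C; then 2, −78 to 0 °C
Reagents that add atoms: none
Why: N-acylation of the lithiated oxazolidinone by an acid chloride is fast at low temperature and touches neither the stereocentre nor the C–Cl bond.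

Step 2
Reactants: 3 (R)-4-benzyl-3-(chloroacetyl)oxazolidin-2-one; 4 methyl vanillate
Product: 5 aryloxyacetyl imide, methyl 4-{2-[(R)-4-benzyl-2-oxooxazolidin-3-yl]-2-oxoethoxy}-3-methoxybenzoate
Conditions: K2CO3, NaI (catalytic), acetone, rt
Reagents that add atoms: none
Why: Williamson ether synthesis at an α-chloro imide, a very reactive SN2 centre further activated by iodide exchange, with a weakly basic phenoxide that leaves the imide carbonyl groups alone.

Step 3
Reactants: 5 aryloxyacetyl imide; 6 4-benzyloxy-3-methoxybenzaldehyde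
Product: 7 syn aldol adduct, the (2R,3S)-3-(4-benzyloxy-3-methoxyphenyl)-3-hydroxy-2-[2-methoxy-4-(methoxycarbonyl)phenoxy]propanoyl imide of 1
Conditions: Bu2BOTf, Et3N, CH2Cl2, −78 to 0 °C; then 6, −78 to 0 °C; H2O2, MeOH, pH 7 buffer
Reagents that add atoms: none
Why: Evans syn aldol reaction, known for aryloxyacetyl imides and aromatic aldehydes: the Z-boron enolate reacts through a closed chair transition state on the face left open by the (R)-auxiliary, which sets C8'' as in the target and C7'' in the threo (syn) sense.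

Step 4
Reactants: 7 syn aldol adduct
Product: 8 threo diol, methyl 4-{[(1S,2S)-1-(4-benzyloxy-3-methoxyphenyl)-1,3-dihydroxypropan-2-yl]oxy}-3-methoxybenzoate
Conditions: NaBH4, THF–H2O, 0 °C to rt
Reagents that add atoms: none
Why: Reductive cleavage of the N-acyl oxazolidinone takes the activated imide carbonyl to the primary alcohol and releases the auxiliary, while the electron-rich aromatic methyl ester is too unreactive to be reduced and no stereocentre is involved.

Step 5
Reactants: 8 threo diol
Product: 9 threo C9'' mono-TBS ether (1S,2S)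
Conditions: TBSCl (one equivalent), imidazole, CH2Cl2, 0 °C
Reagents that add atoms: tert-butyldimethylsilyl chloride CC(C)(C)[Si](C)(C)Cl
Why: Selective silylation, because the unhindered primary hydroxyl reacts much faster than the secondary benzylic C7'' hydroxyl.

Step 6
Reactants: 9 threo C9'' mono-TBS ether
Product: 11 erythro alcohol (1R,2S), via erythro 4-nitrobenzoate 10 (not isolated)
Conditions: PPh3, DIAD, 4-nitrobenzoic acid, THF, 0 °C to rt; then MeOH, K2CO3 (catalytic), rt
Reagents that add atoms: 4-nitrobenzoic acid O=C(O)c1ccc(cc1)[N+](=O)[O-]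
Why: Mitsunobu inversion, precedented on threo arylglycerol β-aryl ethers: the C7'' oxyphosphonium ion is displaced by the carboxylate in an SN2 process that turns threo into erythro (7''R), and base-catalysed transesterification then frees the alcohol without harm to the methyl benzoate or the silyl ether.

Step 7
Reactants: 11 erythro alcohol
Product: 12 erythro bis-TBS ether methyl ester (1R,2S)
Conditions: TBSOTf, 2,6-lutidine, CH2Cl2, 0 °C
Reagents that add atoms: tert-butyldimethylsilyl triflate CC(C)(C)[Si](C)(C)OS(=O)(=O)C(F)(F)F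
Why: Silylation of a hindered secondary alcohol with the silyl triflate and a non-nucleophilic base breaks only the O–H bond, so C7'' keeps its configuration.

Step 8
Reactants: 12 erythro bis-TBS ether methyl ester
Product: 13 benzylic alcohol of fragment A
Conditions: i-Bu2AlH, CH2Cl2, −78 to 0 °C; aq. potassium sodium tartrate
Reagents that add atoms: none
Why: Hydride reduction of the only carbonyl group gives the primary benzylic alcohol, and silyl ethers, benzyl ether and aryl ethers are inert to i-Bu2AlH.

Step 9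
Reactants: 13 benzylic alcohol of fragment A
Product: 14 benzylic bromide of fragment A
Conditions: CBr4, PPh3, CH2Cl2, 0 °C
Reagents that add atoms: tetrabromomethane BrC(Br)(Br)Br
Why: The Appel reaction converts the only free hydroxyl into the bromide under neutral conditions that keep both silyl ethers and the C7'' centre intact.

Step 10
Reactants: 15 5-iodovanillin; 16 4-benzyloxy-3-methoxybenzyl alcohol
Product: 17 4-[(4-benzyloxy-3-methoxybenzyl)oxy]-3-iodo-5-methoxybenzaldehyde
Conditions: PPh3, DIAD, THF, 0 °C to rt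
Reagents that add atoms: none
Why: Mitsunobu etherification works well for an acidic phenol and a primary benzylic alcohol, and it avoids the labile benzylic halide.

Step 11
Reactants: 17 iodo aldehyde; 18 ethyl diazoacetate
Product: 19 ethyl 2-diazo-2-{2-[(4-benzyloxy-3-methoxybenzyl)oxy]-5-formyl-3-methoxyphenyl}acetate
Conditions: Pd(PPh3)4 (catalytic), Ag2CO3 (0.5 equiv), Et3N, toluene, rt
Reagents that add atoms: none
Why: Palladium-catalysed cross-coupling of an aryl iodide with a diazoacetate: zerovalent palladium adds to C–I, the diazo carbon is palladated with loss of its proton, and reductive elimination at room temperature keeps the N2 group, with the formyl group as a spectator.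

Step 12
Reactants: 19 aryl diazoacetate
Product: 21 ethyl (2S,3S)-trans-2-(4-benzyloxy-3-methoxyphenyl)-5-formyl-7-methoxy-2,3-dihydrobenzofuran-3-carboxylate, via cis ester 20 (not isolated)
Conditions: Rh2(R-PTTL)4 (dirhodium tetrakis[N-phthaloyl-(R)-tert-leucinate], catalytic), toluene, −60 to −20 °C; then EtOH, NaOEt (catalytic), 0 °C to rt
Reagents that add atoms: none
Why: Intramolecular 1,5 C–H insertion of a donor/acceptor rhodium carbene into the ether-activated benzylic CH2, a known entry to cis-2-aryl-2,3-dihydrobenzofuran-3-carboxylates: the chiral carboxylate picks one enantiotopic hydrogen and sets C2, catalytic ethoxide then epimerises C3 to the more stable trans ester, and ring opening would be a stereoelectronically slow retro-5-endo-trig process.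

Step 13
Reactants: 21 trans aldehyde ester; 22 (2-carboxyethyl)triphenylphosphonium bromide
Product: 23 (E)-4-[(2S,3S)-2-(4-benzyloxy-3-methoxyphenyl)-3-(ethoxycarbonyl)-7-methoxy-2,3-dihydrobenzofuran-5-yl]but-3-enoic acid
Conditions: 22, NaN(SiMe3)2 (two equivalents per 22), THF, −78 to 0 °C; then 21, −78 °C to rt; 1 M HCl
Reagents that add atoms: none
Why: The Wittig reaction of the carboxylate-bearing ylide with aromatic aldehydes is a standard E-selective route to 4-arylbut-3-enoic acids, and carbonyl addition is much faster than deprotonation at C3.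

Step 14
Reactants: 23 ester acid
Product: 24 (E)-4-[(2S,3R)-2-(4-benzyloxy-3-methoxyphenyl)-3-(hydroxymethyl)-7-methoxy-2,3-dihydrobenzofuran-5-yl]but-3-enoic acid
Conditions: LiBH4, THF, 0 °C to rt; 1 M HCl to pH 3
Reagents that add atoms: none
Why: Chemoselective ester reduction, since LiBH4 reduces the ethyl ester while the acid is masked as its unreactive lithium carboxylate and the styrene is inert.

Step 15
Reactants: 24 hydroxy acid
Product: 26 (E)-4-[(2S,3R)-2-(4-benzyloxy-3-methoxyphenyl)-3-(TBS-oxymethyl)-7-methoxy-2,3-dihydrobenzofuran-5-yl]but-3-enoic acid, via silyl ester 25 (not isolated)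
Conditions: TBSCl, imidazole, DMF, rt; then MeOH–H2O, rt
Reagents that add atoms: tert-butyldimethylsilyl chloride CC(C)(C)[Si](C)(C)Cl
Why: Exhaustive silylation followed by solvolysis of the very labile silyl ester leaves only the robust primary silyl ether.

Step 16
Reactants: 26 silyl ether acid; 1 (R)-4-benzyloxazolidin-2-one
Product: 28 fragment C imide, (R)-4-benzyl-3-[(E)-4-arylbut-3-enoyl]oxazolidin-2-one, via mixed pivalic anhydride 27 (not isolated)
Conditions: t-BuCOCl, Et3N, THF, −20 °C; then LiCl, 1, −20 °C to rt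
Reagents that add atoms: pivaloyl chloride CC(C)(C)C(=O)Cl (retained only in 27)
Why: Mixed-anhydride acylation of the oxazolidinone promoted by LiCl is mild enough for 4-arylbut-3-enoic acids, whose double bond stays in conjugation with the arene.

Step 17
Reactants: 28 fragment C imide; 14 benzylic bromide of fragment A
Product: 29 alkylated imide with (R)-C8'
Conditions: NaN(SiMe3)2, THF, −78 °C; then 14, −78 to −30 °C
Reagents that add atoms: none
Why: Evans alkylation: the chelated Z-sodium dienolate reacts with the reactive benzylic bromide at its α-carbon, which keeps the styrene conjugated, on the face opposite the auxiliary benzyl group, and this sets C8' as R.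

Step 18
Reactants: 29 alkylated imide
Product: 30 (2R,3E)-2-(fragment A arylmethyl)-4-(fragment C aryl)but-3-enoic acid
Conditions: LiOH, H2O2, THF–H2O, 0 °C; Na2SO3; HCl to pH 3
Reagents that add atoms: hydrogen peroxide OO
Why: Hydroperoxide cleavage attacks the exocyclic carbonyl of the branched imide selectively at 0 °C, and the product is held as its carboxylate, which protects the doubly activated C8'–H from exchange and the alkene from migration.

Step 19
Reactants: 30 acid; 31 chloromethyl chlorosulfate
Product: 32 chloromethyl ester of 30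
Conditions: NaHCO3, Bu4NHSO4 (catalytic), CH2Cl2–H2O, rt
Reagents that add atoms: none
Why: Phase-transfer O-alkylation of the carboxylate, in which chlorosulfate leaves in preference to chloride, is the standard mild route to chloromethyl esters, and the bicarbonate medium is too weakly basic to epimerise C8'.

Step 20
Reactants: 32 chloromethyl ester
Product: 33 iodomethyl ester of 30
Conditions: NaI, acetone, rt, dark
Reagents that add atoms: sodium iodide [Na+].[I-]
Why: Finkelstein exchange at the activated O–CH2–Cl carbon, driven by precipitation of NaCl, gives a radical precursor whose C–I bond is abstracted far faster than any other group in the molecule reacts with a stannyl radical.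

Step 21
Reactants: 33 iodomethyl ester
Product: 34 protected trans lactone (8R,8'R) with three TBS ethers and two benzyl ethers
Conditions: Bu3SnH, AIBN (catalytic), benzene, 80 °C, both added by syringe pump over several hours to a dilute (about 5 mM) solution of 33
Reagents that add atoms: none
Why: The stannyl radical abstracts iodine from 33 to give the acyloxymethyl radical at C9, which adds through the less populated E rotamer of the ester to C8 of the C8=C7 styrene, and the resulting C7 radical, stabilised by ring C, takes hydrogen from Bu3SnH and carries the chain. The closest known reaction type is the tin hydride cyclisation of halomethyl and phenylselenomethyl but-3-enoates to γ-butyrolactones. The lactone (C9, O, C9', C8', C8) closes in the 5-exo-trig mode, and the 6-endo alternative is disfavoured because it would place the radical on the non-benzylic C8. The new C8 centre is controlled by C8': in the chair-like transition state the C8' arylmethyl group lies pseudo-equatorial, so C9 bonds to the alkene face that places the C7 arm trans to it, which with (R)-C8' gives (R)-C8. The step needs ring closure to outrun hydrogen transfer to the open radical and 1,5-hydrogen shift from C7', which is secured by the fast addition of the nucleophilic α-oxy radical to a styrene, by the temperature (rotamer exchange) and by the low stationary Bu3SnH concentration. Any cis lactone should be removed by chromatography, because its epimerisation at C8' would lead into the wrong diastereomeric series.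

Step 22
Reactants: 34 protected trans lactone
Product: 35 triol bis(benzyl ether)
Conditions: Bu4NF, AcOH, THF, rt
Reagents that add atoms: none
Why: Fluoride cleaves the three silyl ethers while acetic acid buffers the alkoxides so that the lactone is safe, and with both phenols still benzylated no quinone methide can form at C7'' or C2.

Step 23
Reactants: 35 triol bis(benzyl ether)
Product: 36 target CNP0298853.1
Conditions: H2 (1 atm), Pd on carbon (catalytic), EtOAc–EtOH, rt
Reagents that add atoms: none
Why: Neutral hydrogenolysis removes the two unhindered primary O-benzyl groups much faster than it attacks the secondary ring-embedded C2–O bond or the C7'' alcohol, as is usual for phenylcoumaran and arylglycerol β-aryl ether models, and the reaction is stopped after uptake of two equivalents of H2.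

**Compound list**
1 | (R)-4-benzyloxazolidin-2-one | O=C1N[C@H](Cc2ccccc2)CO1 | starting material
2 | chloroacetyl chloride | ClCC(Cl)=O | starting material
3 | (R)-4-benzyl-3-(chloroacetyl)oxazolidin-2-one | O=C1OC[C@@H](Cc2ccccc2)N1C(=O)CCl | intermediate
4 | methyl vanillate (methyl 4-hydroxy-3-methoxybenzoate) | COC(=O)c1ccc(O)c(OC)c1 | starting material
5 | methyl 4-{2-[(R)-4-benzyl-2-oxooxazolidin-3-yl]-2-oxoethoxy}-3-methoxybenzoate | COC(=O)c1ccc(OCC(=O)N2[C@H](Cc3ccccc3)COC2=O)c(OC)c1 | intermediate
6 | 4-benzyloxy-3-methoxybenzaldehyde | COc1cc(C=O)ccc1OCc1ccccc1 | starting material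
7 | syn aldol adduct (2R,3S), imide of 1 | COc1cc([C@H](O)[C@H](C(=O)N2[C@H](Cc3ccccc3)COC2=O)Oc2ccc(C(=O)OC)cc2OC)ccc1OCc1ccccc1 | intermediate
8 | threo diol (1S,2S) | COc1cc([C@H](O)[C@H](CO)Oc2ccc(C(=O)OC)cc2OC)ccc1OCc1ccccc1 | intermediate
9 | threo C9'' mono-TBS ether (1S,2S) | COc1cc([C@H](O)[C@H](CO[Si](C)(C)C(C)(C)C)Oc2ccc(C(=O)OC)cc2OC)ccc1OCc1ccccc1 | intermediate
10 | erythro C7'' 4-nitrobenzoate (1R,2S) | COc1cc([C@@H](OC(=O)c2ccc(cc2)[N+](=O)[O-])[C@H](CO[Si](C)(C)C(C)(C)C)Oc2ccc(C(=O)OC)cc2OC)ccc1OCc1ccccc1 | intermediate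
11 | erythro alcohol (1R,2S) | COc1cc([C@@H](O)[C@H](CO[Si](C)(C)C(C)(C)C)Oc2ccc(C(=O)OC)cc2OC)ccc1OCc1ccccc1 | intermediate
12 | erythro bis-TBS ether methyl ester (1R,2S) | COc1cc([C@@H](O[Si](C)(C)C(C)(C)C)[C@H](CO[Si](C)(C)C(C)(C)C)Oc2ccc(C(=O)OC)cc2OC)ccc1OCc1ccccc1 | intermediate
13 | benzylic alcohol of fragment A | COc1cc([C@@H](O[Si](C)(C)C(C)(C)C)[C@H](CO[Si](C)(C)C(C)(C)C)Oc2ccc(CO)cc2OC)ccc1OCc1ccccc1 | intermediate
14 | benzylic bromide of fragment A | COc1cc([C@@H](O[Si](C)(C)C(C)(C)C)[C@H](CO[Si](C)(C)C(C)(C)C)Oc2ccc(CBr)cc2OC)ccc1OCc1ccccc1 | intermediate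
15 | 5-iodovanillin (4-hydroxy-3-iodo-5-methoxybenzaldehyde) | COc1cc(C=O)cc(I)c1O | starting material
16 | 4-benzyloxy-3-methoxybenzyl alcohol | COc1cc(CO)ccc1OCc1ccccc1 | starting material
17 | 4-[(4-benzyloxy-3-methoxybenzyl)oxy]-3-iodo-5-methoxybenzaldehyde | COc1cc(C=O)cc(I)c1OCc1ccc(OCc2ccccc2)c(OC)c1 | intermediate
18 | ethyl diazoacetate | CCOC(=O)C=[N+]=[N-] | starting material
19 | ethyl 2-diazo-2-{2-[(4-benzyloxy-3-methoxybenzyl)oxy]-5-formyl-3-methoxyphenyl}acetate | CCOC(=O)C(=[N+]=[N-])c1cc(C=O)cc(OC)c1OCc1ccc(OCc2ccccc2)c(OC)c1 | intermediate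
20 | ethyl (2S,3R)-cis-2-(4-benzyloxy-3-methoxyphenyl)-5-formyl-7-methoxy-2,3-dihydrobenzofuran-3-carboxylate | O=Cc1cc(OC)c2c(c1)[C@@H](C(=O)OCC)[C@@H](c1ccc(OCc3ccccc3)c(OC)c1)O2 | intermediate
21 | ethyl (2S,3S)-trans-2-(4-benzyloxy-3-methoxyphenyl)-5-formyl-7-methoxy-2,3-dihydrobenzofuran-3-carboxylate | O=Cc1cc(OC)c2c(c1)[C@H](C(=O)OCC)[C@@H](c1ccc(OCc3ccccc3)c(OC)c1)O2 | intermediate
22 | (2-carboxyethyl)triphenylphosphonium bromide | OC(=O)CC[P+](c1ccccc1)(c1ccccc1)c1ccccc1.[Br-] | starting material
23 | (E)-butenoic acid with C3 ethyl ester (2S,3S) | OC(=O)C/C=C/c1cc(OC)c2c(c1)[C@H](C(=O)OCC)[C@@H](c1ccc(OCc3ccccc3)c(OC)c1)O2 | intermediate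
24 | (E)-butenoic acid with C3 hydroxymethyl (2S,3R) | OC(=O)C/C=C/c1cc(OC)c2c(c1)[C@H](CO)[C@@H](c1ccc(OCc3ccccc3)c(OC)c1)O2 | intermediate
25 | TBS ester of the TBS ether (2S,3R) | CC(C)(C)[Si](C)(C)OC(=O)C/C=C/c1cc(OC)c2c(c1)[C@H](CO[Si](C)(C)C(C)(C)C)[C@@H](c1ccc(OCc3ccccc3)c(OC)c1)O2 | intermediate
26 | (E)-butenoic acid with C3 TBS-oxymethyl (2S,3R) | OC(=O)C/C=C/c1cc(OC)c2c(c1)[C@H](CO[Si](C)(C)C(C)(C)C)[C@@H](c1ccc(OCc3ccccc3)c(OC)c1)O2 | intermediate
27 | mixed pivalic anhydride of 26 | CC(C)(C)C(=O)OC(=O)C/C=C/c1cc(OC)c2c(c1)[C@H](CO[Si](C)(C)C(C)(C)C)[C@@H](c1ccc(OCc3ccccc3)c(OC)c1)O2 | intermediate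
28 | fragment C imide | O=C1OC[C@@H](Cc2ccccc2)N1C(=O)C/C=C/c1cc(OC)c2c(c1)[C@H](CO[Si](C)(C)C(C)(C)C)[C@@H](c1ccc(OCc3ccccc3)c(OC)c1)O2 | intermediate
29 | alkylated imide (8'R) | COc1cc([C@@H](O[Si](C)(C)C(C)(C)C)[C@H](CO[Si](C)(C)C(C)(C)C)Oc2ccc(C[C@H](/C=C/c3cc(OC)c4c(c3)[C@H](CO[Si](C)(C)C(C)(C)C)[C@@H](c3ccc(OCc5ccccc5)c(OC)c3)O4)C(=O)N3[C@H](Cc5ccccc5)COC3=O)cc2OC)ccc1OCc1ccccc1 | intermediate
30 | (2R,3E)-acid | COc1cc([C@@H](O[Si](C)(C)C(C)(C)C)[C@H](CO[Si](C)(C)C(C)(C)C)Oc2ccc(C[C@H](/C=C/c3cc(OC)c4c(c3)[C@H](CO[Si](C)(C)C(C)(C)C)[C@@H](c3ccc(OCc5ccccc5)c(OC)c3)O4)C(=O)O)cc2OC)ccc1OCc1ccccc1 | intermediate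
31 | chloromethyl chlorosulfate | ClCOS(=O)(=O)Cl | starting material
32 | chloromethyl ester of 30 | COc1cc([C@@H](O[Si](C)(C)C(C)(C)C)[C@H](CO[Si](C)(C)C(C)(C)C)Oc2ccc(C[C@H](/C=C/c3cc(OC)c4c(c3)[C@H](CO[Si](C)(C)C(C)(C)C)[C@@H](c3ccc(OCc5ccccc5)c(OC)c3)O4)C(=O)OCCl)cc2OC)ccc1OCc1ccccc1 | intermediate
33 | iodomethyl ester of 30 | COc1cc([C@@H](O[Si](C)(C)C(C)(C)C)[C@H](CO[Si](C)(C)C(C)(C)C)Oc2ccc(C[C@H](/C=C/c3cc(OC)c4c(c3)[C@H](CO[Si](C)(C)C(C)(C)C)[C@@H](c3ccc(OCc5ccccc5)c(OC)c3)O4)C(=O)OCI)cc2OC)ccc1OCc1ccccc1 | intermediate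
34 | protected trans lactone (8R,8'R) | COc1cc([C@@H](O[Si](C)(C)C(C)(C)C)[C@H](CO[Si](C)(C)C(C)(C)C)Oc2ccc(C[C@H]3C(=O)OC[C@@H]3Cc3cc(OC)c4c(c3)[C@H](CO[Si](C)(C)C(C)(C)C)[C@@H](c3ccc(OCc5ccccc5)c(OC)c3)O4)cc2OC)ccc1OCc1ccccc1 | intermediate
35 | triol bis(benzyl ether) | COc1cc([C@@H](O)[C@H](CO)Oc2ccc(C[C@H]3C(=O)OC[C@@H]3Cc3cc(OC)c4c(c3)[C@H](CO)[C@@H](c3ccc(OCc5ccccc5)c(OC)c3)O4)cc2OC)ccc1OCc1ccccc1 | intermediate
36 | CNP0298853.1 | COc1cc([C@@H](O)[C@H](CO)Oc2ccc(C[C@H]3C(=O)OC[C@@H]3Cc3cc(OC)c4c(c3)[C@H](CO)[C@@H](c3ccc(O)c(OC)c3)O4)cc2OC)ccc1O | target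

**Count**
Total: 23 steps. Longest linear sequence: 16 steps (steps 1–9 and 17–23). The fragment C branch (steps 10–16) joins at step 17.

**Steps most likely to fail**

Step 21. Hydrogen transfer to the open-chain acyloxymethyl radical may occur before the ester reaches its reactive rotamer, or the facial bias at C8 may be weak. The fallback sets out from aldehyde 21 and bromide 14 and returns at 34; it builds the lactone first and makes C8'–C7' last. Aldehyde 21 undergoes Stobbe condensation with dimethyl succinate (t-BuOK, t-BuOH) to give the E-configured benzylidenesuccinic half-ester F1. Homogeneous asymmetric hydrogenation with [Rh(cod)((S,S)-Et-DuPhos)]OTf, using the ligand enantiomer that delivers the R centre and leaving the benzyl ethers untouched, gives the (R)-arylmethylsuccinic acid 1-methyl ester F2. LiBH4 reduces both ester groups but not the carboxylate, and acidic work-up closes the (R)-β-arylmethyl-γ-butyrolactone alcohol F3. TBSCl and imidazole give the lactone silyl ether F4. Its lithium enolate (LiN(SiMe3)2, THF, −78 °C) is alkylated by 14 anti to the C8 substituent and gives 34.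

Step 12. The catalyst may differentiate the two enantiotopic benzylic C–H bonds incompletely, or the carbene may be diverted by the formyl oxygen or by dimerisation. The fallback sets out from 17 and returns at 21; it moves stereocontrol into a covalently bound auxiliary. Commercial (S)-2-hydroxy-1-(pyrrolidin-1-yl)propan-1-one is converted with glyoxylic acid chloride tosylhydrazone and Et3N into the lactamide diazoacetate F5. This is coupled with 17 under the conditions of step 11 to give the auxiliary-bearing aryl diazoacetate F6. Insertion with the matched enantiomer of Rh2(DOSP)4 (dirhodium tetrakis[N-(4-dodecylphenylsulfonyl)prolinate]) should give the (2S,3S)-trans lactamide ester F7 directly. Ethanolysis with Ti(OEt)4 in EtOH then gives 21.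

Step 11. Coupling may be sluggish at the iodide flanked by the bulky benzyloxy group, so that palladium-induced loss of N2 from the diazo partner overtakes it. The fallback sets out from 17 and returns at 19; it makes the aryl–carbon bond first and introduces nitrogen afterwards. HC(OMe)3 and catalytic TsOH in MeOH give the dimethyl acetal F8. Negishi-type coupling with the Reformatsky reagent BrZnCH2CO2Et (Pd(dba)2, P(t-Bu)3, THF) gives the arylacetate acetal F9. Dilute aqueous acid frees the formyl arylacetate F10. Diazo transfer with 4-acetamidobenzenesulfonyl azide and DBU in MeCN then gives 19.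

**Further compounds**
F1 | step 21 | (E)-benzylidenesuccinic half-ester from 21 | OC(=O)C/C(C(=O)OC)=C\c1cc(OC)c2c(c1)[C@H](C(=O)OCC)[C@@H](c1ccc(OCc3ccccc3)c(OC)c1)O2
F2 | step 21 | (R)-2-(arylmethyl)succinic acid 1-methyl ester | OC(=O)C[C@@H](Cc1cc(OC)c2c(c1)[C@H](C(=O)OCC)[C@@H](c1ccc(OCc3ccccc3)c(OC)c1)O2)C(=O)OC
F3 | step 21 | (R)-β-(arylmethyl)-γ-butyrolactone with C3 hydroxymethyl | O=C1C[C@@H](Cc2cc(OC)c3c(c2)[C@H](CO)[C@@H](c2ccc(OCc4ccccc4)c(OC)c2)O3)CO1
F4 | step 21 | TBS ether of F3 | O=C1C[C@@H](Cc2cc(OC)c3c(c2)[C@H](CO[Si](C)(C)C(C)(C)C)[C@@H](c2ccc(OCc4ccccc4)c(OC)c2)O3)CO1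
F5 | step 12 | (S)-1-oxo-1-(pyrrolidin-1-yl)propan-2-yl diazoacetate | C[C@H](OC(=O)C=[N+]=[N-])C(=O)N1CCCC1
F6 | step 12 | aryl diazoacetate carrying the (S)-lactamide auxiliary | C[C@H](OC(=O)C(=[N+]=[N-])c1cc(C=O)cc(OC)c1OCc1ccc(OCc2ccccc2)c(OC)c1)C(=O)N1CCCC1
F7 | step 12 | (2S,3S)-trans-dihydrobenzofuran (S)-lactamide ester | O=Cc1cc(OC)c2c(c1)[C@H](C(=O)O[C@@H](C)C(=O)N1CCCC1)[C@@H](c1ccc(OCc3ccccc3)c(OC)c1)O2
F8 | step 11 | dimethyl acetal of 17 | COc1cc(C(OC)OC)cc(I)c1OCc1ccc(OCc2ccccc2)c(OC)c1
F9 | step 11 | ethyl arylacetate dimethyl acetal | CCOC(=O)Cc1cc(C(OC)OC)cc(OC)c1OCc1ccc(OCc2ccccc2)c(OC)c1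
F10 | step 11 | ethyl 2-{2-[(4-benzyloxy-3-methoxybenzyl)oxy]-5-formyl-3-methoxyphenyl}acetate | CCOC(=O)Cc1cc(C=O)cc(OC)c1OCc1ccc(OCc2ccccc2)c(OC)c1
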